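The target is cut at C1–C10 of the seven-membered ring (numbering: seven-membered ring C1(OAr)–C2–C3(Me)–C7(OH)–C8–C9–C10(Me,OH); five-membered ring C3–C4–C5–C6(iPr)–C7). C1 and C10 are neighbours and both carry oxygen, so the bond is made by joining two carbonyl carbons: a carbene-catalysed intramolecular crossed benzoin reaction turns the C1 aldehyde into an acyl anion equivalent that adds to the C10 methyl ketone. One operation closes the seven-membered ring, forms C1–C10 and sets the C10 carbinol, leaving a C1 ketone for reduction. The precursor is a cyclopentane with cis CH2CHO (on C3) and CH2CH2COCH3 (on C7) arms and a C7 triethylsilyl ether, built from (S)-limonene.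

Key step: step 11

Remark 1: atom labels C1–C10 in all steps are those of the opening paragraph.
Remark 2: the sense of induction of the triazolium salt on this cis-fused substrate cannot be derived from the structures alone; the (5aR,10bS) antipode is written in step 11, and its mirror image takes its place if the first run shows the C10 epimer.

Step 1
Reactants: 1 (S)-(−)-limonene
Product: 2 (S)-p-menth-1-ene [(4S)-1-methyl-4-(propan-2-yl)cyclohex-1-ene]
Conditions: H2 (1 atm, 1 equiv), PtO2 (cat.), EtOH, rt
Reagents that add atoms: none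
Why: Heterogeneous hydrogenation over PtO2 takes the 1,1-disubstituted isopropenyl double bond well before the trisubstituted ring double bond, so uptake of one equivalent should give the mono-ene without touching the stereocentre.

Step 2
Reactants: 2 (S)-p-menth-1-ene
Product: 4 (3S)-6-oxo-3-(propan-2-yl)heptanal, via ozonide 3 (not isolated)
Conditions: O3, CH2Cl2, −78 °C; then Me2S, −78 °C → rt
Reagents that add atoms: ozone, [O-][O+]=O
Why: Ozonolysis with reductive work-up cleaves the ring double bond to the methyl ketone and the aldehyde, and the stereocentre, which is not α to either carbonyl group, cannot epimerise.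

Step 3
Reactants: 4 (3S)-6-oxo-3-(propan-2-yl)heptanal
Product: 6 (5R)-2-methyl-5-(propan-2-yl)cyclopent-1-ene-1-carbaldehyde, via aldol adduct 5 (not isolated)
Conditions: piperidine (cat.), AcOH (cat.), toluene, reflux, water removed
Reagents that add atoms: none
Why: Intramolecular aldol condensation under amine–acid catalysis: the enamine of the aldehyde adds to the methyl ketone and water is lost, which should give the cyclopentene aldehyde holding ring carbons C3–C7, with the C6 centre intact because it is never α to a carbonyl group.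

Step 4
Reactants: 6 (5R)-2-methyl-5-(propan-2-yl)cyclopent-1-ene-1-carbaldehyde
Product: 7 [(5R)-2-methyl-5-(propan-2-yl)cyclopent-1-en-1-yl]methanol
Conditions: NaBH4, CeCl3·7H2O, MeOH, 0 °C
Reagents that add atoms: none
Why: Luche reduction delivers hydride to the carbonyl carbon of the conjugated aldehyde only and should give the primary allylic alcohol.

Step 5
Reactants: 7 [(5R)-2-methyl-5-(propan-2-yl)cyclopent-1-en-1-yl]methanol; 8 triethyl orthoacetate
Product: 11 ethyl 2-[(1R,3R)-1-methyl-2-methylidene-3-(propan-2-yl)cyclopentyl]acetate, via mixed orthoester 9 (not isolated), via ketene acetal 10 (not isolated)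
Conditions: MeC(OEt)3 (excess), EtCO2H (cat.), 140 °C, EtOH distilled off
Reagents that add atoms: triethyl orthoacetate (8), CCOC(C)(OCC)OCC
Why: Johnson–Claisen rearrangement: the [3,3]-sigmatropic shift of the ketene acetal makes the C3–C2 bond and the quaternary centre C3 regiospecifically, and the chair-like transition state should keep the migrating C–O–C unit on the ring face opposite the neighbouring C6 isopropyl group, so the ester arm ends up trans to isopropyl and the methyl group cis to it.

Step 6
Reactants: 11 ethyl 2-[(1R,3R)-1-methyl-2-methylidene-3-(propan-2-yl)cyclopentyl]acetate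
Product: 13 ethyl 2-[(1R,3R)-1-methyl-2-oxo-3-(propan-2-yl)cyclopentyl]acetate, via ozonide 12 (not isolated)
Conditions: O3, CH2Cl2, −78 °C; then PPh3, −78 °C → rt
Reagents that add atoms: ozone, [O-][O+]=O
Why: Ozonolysis of the exocyclic methylene group with phosphine work-up unveils the C7 ketone under neutral conditions, so the C6 centre, now α to a carbonyl group, should not epimerise.

Step 7
Reactants: 13 ethyl 2-[(1R,3R)-1-methyl-2-oxo-3-(propan-2-yl)cyclopentyl]acetate; 14 4-bromo-2-methylbut-1-ene
Product: 17 ethyl 2-[(1R,2S,3R)-2-hydroxy-1-methyl-2-(3-methylbut-3-en-1-yl)-3-(propan-2-yl)cyclopentyl]acetate, via Grignard reagent 15 (not isolated), via organocerium reagent 16 (not isolated)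
Conditions: 14, Mg, THF, rt; anhydrous CeCl3, THF, −78 °C; then 13, −78 °C; aq. NH4Cl
Reagents that add atoms: 4-bromo-2-methylbut-1-ene (14), C=C(C)CCBr
Why: Organocerium addition to a ketone: the weakly basic, carbonyl-selective reagent should add to the hindered, enolisable C7 ketone faster than it attacks the ester or removes the C6 proton, and it should enter from the ring face opposite both the C6 isopropyl and the C3 methyl group, which sets C7 with the hydroxyl cis to methyl and isopropyl and the new chain cis to the C3 arm.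

Step 8
Reactants: 17 ethyl 2-[(1R,2S,3R)-2-hydroxy-1-methyl-2-(3-methylbut-3-en-1-yl)-3-(propan-2-yl)cyclopentyl]acetate
Product: 18 ethyl 2-[(1R,2S,3R)-1-methyl-2-(3-methylbut-3-en-1-yl)-3-(propan-2-yl)-2-[(triethylsilyl)oxy]cyclopentyl]acetate
Conditions: Et3SiOTf, 2,6-lutidine, CH2Cl2, 0 °C → rt
Reagents that add atoms: triethylsilyl trifluoromethanesulfonate, CC[Si](CC)(CC)OS(=O)(=O)C(F)(F)F
Why: A silyl triflate with a hindered pyridine base is the standard means of capping a congested tertiary alcohol; the triethylsilyl ether is preferred to a trimethylsilyl ether because it should outlast chromatography, ozonolysis and the acetic acid of step 12, and its task is to keep the C7 oxygen from closing a spiro-hemiketal onto the C10 ketone of 21 or a bridged one onto the C1 ketone of 22.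

Step 9
Reactants: 18 ethyl 2-[(1R,2S,3R)-1-methyl-2-(3-methylbut-3-en-1-yl)-3-(propan-2-yl)-2-[(triethylsilyl)oxy]cyclopentyl]acetate
Product: 19 2-[(1R,2S,3R)-1-methyl-2-(3-methylbut-3-en-1-yl)-3-(propan-2-yl)-2-[(triethylsilyl)oxy]cyclopentyl]acetaldehyde
Conditions: i-Bu2AlH (1.1 equiv), CH2Cl2, −78 °C; MeOH, then aq. potassium sodium tartrate
Reagents that add atoms: none
Why: Partial reduction of an ester with i-Bu2AlH: at −78 °C the aluminium hemiacetal of this β-quaternary ester should persist until the quench and then release the C1 aldehyde, while the silyl ether and the double bond are inert.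

Step 10
Reactants: 19 2-[(1R,2S,3R)-1-methyl-2-(3-methylbut-3-en-1-yl)-3-(propan-2-yl)-2-[(triethylsilyl)oxy]cyclopentyl]acetaldehyde
Product: 21 2-[(1R,2S,3R)-1-methyl-2-(3-oxobutyl)-3-(propan-2-yl)-2-[(triethylsilyl)oxy]cyclopentyl]acetaldehyde, via ozonide 20 (not isolated)
Conditions: O3, CH2Cl2, −78 °C, stopped at first blue colour; then PPh3, −78 °C → rt
Reagents that add atoms: ozone, [O-][O+]=O
Why: Ozonolysis with phosphine work-up converts the 1,1-disubstituted double bond into the C10 methyl ketone under neutral conditions that the aldehyde, the silyl ether and the stereocentres should tolerate.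

Step 11
Reactants: 21 2-[(1R,2S,3R)-1-methyl-2-(3-oxobutyl)-3-(propan-2-yl)-2-[(triethylsilyl)oxy]cyclopentyl]acetaldehyde
Product: 22 (1R,3aR,6R,8aS)-6-hydroxy-3a,6-dimethyl-1-(propan-2-yl)-8a-[(triethylsilyl)oxy]octahydroazulen-5(1H)-one (C1 ketone; C10 tertiary carbinol)
Conditions: (5aR,10bS)-2-(pentafluorophenyl)-5a,10b-dihydro-4H,6H-indeno[2,1-b][1,2,4]triazolo[4,3-d][1,4]oxazin-2-ium tetrafluoroborate (20 mol%), i-Pr2NEt (0.5 equiv), CH2Cl2 (0.02 M), 40 °C, argon
Reagents that add atoms: none
Why: Proposed new method: the triazolylidene freed by the amine adds to the C1 aldehyde, which is far more electrophilic than the C10 ketone, proton transfer gives the enaminol whose C1 is now nucleophilic, C1 attacks the C10 ketone, and proton transfer with loss of the carbene releases the α-hydroxy ketone. The closest known reaction type is the carbene-catalysed intramolecular crossed benzoin cyclisation of keto-aldehydes to tertiary α-hydroxy ketones, established for five- and six-membered rings, so only the ring size is new. The seven-membered ring closes in a 7-exo-trig mode, helped by the cis arrangement of the two arms on the cyclopentane (fixed in step 7), which holds C1 and C10 close. The new stereocentre C10 (10R, hydroxyl on the face of the seven-membered ring opposite the C3 methyl and the C7 silyloxy group) is set by the chiral triazolylidene acting together with the cis-fused template, a case of double stereodifferentiation in which the antipode of the catalyst is the control element. The step needs acyl anion formation at the aldehyde only, suppression of the two possible six-membered aldol closures (C2 onto C10, C9 onto C1) and of intermolecular benzoin coupling; the electron-poor N-pentafluorophenyl triazolium salt used with a weak amine base, the high dilution and the hindered β-quaternary aldehyde serve these ends, and the C7 triethylsilyl ether keeps the C7 oxygen out of the reaction.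

Step 12
Reactants: 22 (1R,3aR,6R,8aS)-6-hydroxy-3a,6-dimethyl-1-(propan-2-yl)-8a-[(triethylsilyl)oxy]octahydroazulen-5(1H)-one
Product: 24 (3R,3aS,6R,7R,8aR)-6,8a-dimethyl-3-(propan-2-yl)decahydroazulene-3a,6,7-triol, via silyl diol 23 (not isolated)
Conditions: Me4NBH(OAc)3, MeCN/AcOH (1:1), −25 → 0 °C; then aq. HF (48%), 0 °C → rt
Reagents that add atoms: none
Why: Hydroxyl-directed triacetoxyborohydride reduction (Evans–Saksena reduction): the C10 hydroxyl binds boron and delivers hydride to its own face of the C1 ketone, which is also the face remote from the C3 and C10 methyl groups, so the C1 hydroxyl should come out trans to the C10 hydroxyl (1R), and aqueous HF then removes the triethylsilyl group, which until that point keeps the C7 oxygen from delivering hydride to the other face.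

Step 13
Reactants: 24 (3R,3aS,6R,7R,8aR)-6,8a-dimethyl-3-(propan-2-yl)decahydroazulene-3a,6,7-triol; 25 p-anisoyl chloride
Product: 26 (1R,3aR,5R,6R,8aS)-6,8a-dihydroxy-3a,6-dimethyl-1-(propan-2-yl)decahydroazulen-5-yl 4-methoxybenzoate (CNP0244624.1)
Conditions: 25 (1.3 equiv), pyridine, DMAP (cat.), CH2Cl2, 0 °C → rt
Reagents that add atoms: p-anisoyl chloride (25), COc1ccc(C(Cl)=O)cc1
Why: Acylation of an alcohol with an acid chloride under nucleophilic catalysis: only the secondary C1 hydroxyl should react, the tertiary hydroxyls at C7 and C10 being far slower, and no stereocentre is touched.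

Compound list
1 | (S)-(−)-limonene, (4S)-1-methyl-4-(prop-1-en-2-yl)cyclohex-1-ene | C=C(C)[C@H]1CCC(C)=CC1 | starting material
2 | (S)-p-menth-1-ene, (4S)-1-methyl-4-(propan-2-yl)cyclohex-1-ene | CC(C)[C@H]1CCC(C)=CC1 | intermediate
3 | ozonide of 2, 1-methyl-4-(propan-2-yl)-7,8,9-trioxabicyclo[4.2.1]nonane (isopropyl centre as in 2; both bridgehead arrangements) | CC12CC[C@H](C(C)C)CC(OO1)O2 | intermediate
4 | (3S)-6-oxo-3-(propan-2-yl)heptanal | CC(=O)CC[C@H](C(C)C)CC=O | intermediate
5 | aldol adduct, (5R)-2-hydroxy-2-methyl-5-(propan-2-yl)cyclopentane-1-carbaldehyde (C1 and C2 of the ring as a mixture) | O=CC1C(C)(O)CC[C@@H]1C(C)C | intermediate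
6 | (5R)-2-methyl-5-(propan-2-yl)cyclopent-1-ene-1-carbaldehyde | O=CC1=C(C)CC[C@@H]1C(C)C | intermediate
7 | [(5R)-2-methyl-5-(propan-2-yl)cyclopent-1-en-1-yl]methanol | OCC1=C(C)CC[C@@H]1C(C)C | intermediate
8 | triethyl orthoacetate (1,1,1-triethoxyethane) | CCOC(C)(OCC)OCC | starting material
9 | mixed orthoester, 1,1-diethoxy-1-{[(5R)-2-methyl-5-(propan-2-yl)cyclopent-1-en-1-yl]methoxy}ethane | CCOC(C)(OCC)OCC1=C(C)CC[C@@H]1C(C)C | intermediate
10 | ketene acetal, 1-ethoxy-1-{[(5R)-2-methyl-5-(propan-2-yl)cyclopent-1-en-1-yl]methoxy}ethene | C=C(OCC)OCC1=C(C)CC[C@@H]1C(C)C | intermediate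
11 | ethyl 2-[(1R,3R)-1-methyl-2-methylidene-3-(propan-2-yl)cyclopentyl]acetate | CCOC(=O)C[C@@]1(C)CC[C@H](C(C)C)C1=C | intermediate
12 | spiro-ozonide of 11 (1,2,4-trioxolane spiro-fused at C7; C3 and C6 as in 11; mixture at the spiro carbon) | CCOC(=O)C[C@@]1(C)CC[C@H](C(C)C)C12OCOO2 | intermediate
13 | ethyl 2-[(1R,3R)-1-methyl-2-oxo-3-(propan-2-yl)cyclopentyl]acetate | CCOC(=O)C[C@@]1(C)CC[C@H](C(C)C)C1=O | intermediate
14 | 4-bromo-2-methylbut-1-ene | C=C(C)CCBr | starting material
15 | (3-methylbut-3-en-1-yl)magnesium bromide | C=C(C)CC[Mg]Br | intermediate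
16 | dichloro(3-methylbut-3-en-1-yl)cerium | C=C(C)CC[Ce](Cl)Cl | intermediate
17 | ethyl 2-[(1R,2S,3R)-2-hydroxy-1-methyl-2-(3-methylbut-3-en-1-yl)-3-(propan-2-yl)cyclopentyl]acetate | CCOC(=O)C[C@@]1(C)CC[C@H](C(C)C)[C@@]1(O)CCC(C)=C | intermediate
18 | ethyl 2-[(1R,2S,3R)-1-methyl-2-(3-methylbut-3-en-1-yl)-3-(propan-2-yl)-2-[(triethylsilyl)oxy]cyclopentyl]acetate | CCOC(=O)C[C@@]1(C)CC[C@H](C(C)C)[C@@]1(O[Si](CC)(CC)CC)CCC(C)=C | intermediate
19 | 2-[(1R,2S,3R)-1-methyl-2-(3-methylbut-3-en-1-yl)-3-(propan-2-yl)-2-[(triethylsilyl)oxy]cyclopentyl]acetaldehyde | O=CC[C@@]1(C)CC[C@H](C(C)C)[C@@]1(O[Si](CC)(CC)CC)CCC(C)=C | intermediate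
20 | ozonide of 19 (3-methyl-1,2,4-trioxolan-3-yl in place of the isopropenyl group; mixture at the new centre) | O=CC[C@@]1(C)CC[C@H](C(C)C)[C@@]1(O[Si](CC)(CC)CC)CCC2(C)OCOO2 | intermediate
21 | 2-[(1R,2S,3R)-1-methyl-2-(3-oxobutyl)-3-(propan-2-yl)-2-[(triethylsilyl)oxy]cyclopentyl]acetaldehyde (keto-aldehyde; 3R,6R,7S in the C1–C10 labels) | O=CC[C@@]1(C)CC[C@H](C(C)C)[C@@]1(O[Si](CC)(CC)CC)CCC(C)=O | intermediate
22 | (1R,3aR,6R,8aS)-6-hydroxy-3a,6-dimethyl-1-(propan-2-yl)-8a-[(triethylsilyl)oxy]octahydroazulen-5(1H)-one (3R,6R,7S,10R in the C1–C10 labels) | O=C1C[C@@]2(C)CC[C@H](C(C)C)[C@@]2(O[Si](CC)(CC)CC)CC[C@@]1(C)O | intermediate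
23 | (1R,3aR,5R,6R,8aS)-3a,6-dimethyl-1-(propan-2-yl)-8a-[(triethylsilyl)oxy]decahydroazulene-5,6-diol (trans-diol) | O[C@@H]1C[C@@]2(C)CC[C@H](C(C)C)[C@@]2(O[Si](CC)(CC)CC)CC[C@@]1(C)O | intermediate
24 | (3R,3aS,6R,7R,8aR)-6,8a-dimethyl-3-(propan-2-yl)decahydroazulene-3a,6,7-triol | O[C@@H]1C[C@@]2(C)CC[C@H](C(C)C)[C@@]2(O)CC[C@@]1(C)O | intermediate
25 | p-anisoyl chloride (4-methoxybenzoyl chloride) | COc1ccc(C(Cl)=O)cc1 | starting material
26 | (1R,3aR,5R,6R,8aS)-6,8a-dihydroxy-3a,6-dimethyl-1-(propan-2-yl)decahydroazulen-5-yl 4-methoxybenzoate (1R,3R,6R,7S,10R in the C1–C10 labels) | COc1ccc(C(=O)O[C@@H]2C[C@@]3(C)CC[C@H](C(C)C)[C@@]3(O)CC[C@@]2(C)O)cc1 | target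

Total step count: 13. Longest linear sequence: 13 steps (1 → 26).

Steps most likely to fail

Step 11 (carries the label). The seven-membered closure may be slower than aldol closure of the keto-aldehyde or than loss of the catalyst, or attack may fall on the wrong face of the C10 ketone. The fallback uses known reactions only, sets out from 19 and comes back at 22, replacing steps 10 and 11. Wittig methylenation of 19 (Ph3P=CH2, THF, 0 °C) should give the diene triethyl{[(1S,2R,5R)-2-methyl-1-(3-methylbut-3-en-1-yl)-5-(propan-2-yl)-2-(prop-2-en-1-yl)cyclopentyl]oxy}silane F1. Ring-closing metathesis with second-generation Grubbs catalyst (CH2Cl2, 40 °C) then joins C1 and C10 as a trisubstituted double bond in the bicyclic alkene triethyl{[(3R,3aS,8aR)-6,8a-dimethyl-3-(propan-2-yl)-2,3,4,5,8,8a-hexahydroazulen-3a(1H)-yl]oxy}silane F2. Dihydroxylation (OsO4 cat., N-methylmorpholine N-oxide, acetone–water) is expected on the face away from the C3 methyl and C7 silyloxy groups and should give the cis-diol (1R,3aR,5S,6R,8aS)-3a,6-dimethyl-1-(propan-2-yl)-8a-[(triethylsilyl)oxy]decahydroazulene-5,6-diol F3. Parikh–Doering oxidation (SO3·pyridine, DMSO, Et3N) of its secondary C1 hydroxyl erases the C1 centre and leads to 22.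

Step 5. Facial discrimination in the sigmatropic shift may be insufficient at 140 °C, or bond formation at the fully substituted alkene carbon may be slow enough for the acid to degrade the allylic alcohol. The fallback sets out from 7 and comes back at 11, using the ester-enolate variant of the rearrangement, which runs more than a hundred degrees lower. Acetylation (Ac2O, pyridine, DMAP) gives [(5R)-2-methyl-5-(propan-2-yl)cyclopent-1-en-1-yl]methyl acetate F4. Treatment with LiN(i-Pr)2 and Me3SiCl (THF, −78 °C → rt; Ireland–Claisen rearrangement) forms the silyl ketene acetal trimethyl[(1-{[(5R)-2-methyl-5-(propan-2-yl)cyclopent-1-en-1-yl]methoxy}ethenyl)oxy]silane F5. This should rearrange to trimethylsilyl 2-[(1R,3R)-1-methyl-2-methylidene-3-(propan-2-yl)cyclopentyl]acetate F6, which aqueous work-up hydrolyses to 2-[(1R,3R)-1-methyl-2-methylidene-3-(propan-2-yl)cyclopentyl]acetic acid F7. Ethylation (EtI, K2CO3, DMF) returns 11.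

Step 7. The organometallic may attack the ester carbonyl, above all if the hindered ketone calls for excess reagent or higher temperature. The fallback sets out from 11 and comes back at 17, carrying the C1 arm as a carboxylate, which organocerium reagents do not attack. Saponification of 11 (LiOH, THF/MeOH/H2O) gives 2-[(1R,3R)-1-methyl-2-methylidene-3-(propan-2-yl)cyclopentyl]acetic acid F7, the acid already met above. Ozonolysis (O3, CH2Cl2, −78 °C; PPh3) passes through the spiro-ozonide of the acid F8 to 2-[(1R,3R)-1-methyl-2-oxo-3-(propan-2-yl)cyclopentyl]acetic acid F9. An excess of organocerium reagent 16 (the first equivalent removes the acid proton) then adds to the ketone with the same facial preference and should give 2-[(1R,2S,3R)-2-hydroxy-1-methyl-2-(3-methylbut-3-en-1-yl)-3-(propan-2-yl)cyclopentyl]acetic acid F10. Ethylation (EtI, K2CO3, DMF) gives 17.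

Further compounds
F1 | step 11 | triethyl{[(1S,2R,5R)-2-methyl-1-(3-methylbut-3-en-1-yl)-5-(propan-2-yl)-2-(prop-2-en-1-yl)cyclopentyl]oxy}silane | C=CC[C@@]1(C)CC[C@H](C(C)C)[C@@]1(O[Si](CC)(CC)CC)CCC(C)=C
F2 | step 11 | triethyl{[(3R,3aS,8aR)-6,8a-dimethyl-3-(propan-2-yl)-2,3,4,5,8,8a-hexahydroazulen-3a(1H)-yl]oxy}silane | CC1=CC[C@@]2(C)CC[C@H](C(C)C)[C@@]2(O[Si](CC)(CC)CC)CC1
F3 | step 11 | (1R,3aR,5S,6R,8aS)-3a,6-dimethyl-1-(propan-2-yl)-8a-[(triethylsilyl)oxy]decahydroazulene-5,6-diol | O[C@H]1C[C@@]2(C)CC[C@H](C(C)C)[C@@]2(O[Si](CC)(CC)CC)CC[C@@]1(C)O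
F4 | step 5 | [(5R)-2-methyl-5-(propan-2-yl)cyclopent-1-en-1-yl]methyl acetate | CC(=O)OCC1=C(C)CC[C@@H]1C(C)C
F5 | step 5 | trimethyl[(1-{[(5R)-2-methyl-5-(propan-2-yl)cyclopent-1-en-1-yl]methoxy}ethenyl)oxy]silane | C=C(O[Si](C)(C)C)OCC1=C(C)CC[C@@H]1C(C)C
F6 | step 5 | trimethylsilyl 2-[(1R,3R)-1-methyl-2-methylidene-3-(propan-2-yl)cyclopentyl]acetate | C[Si](C)(C)OC(=O)C[C@@]1(C)CC[C@H](C(C)C)C1=C
F7 | step 5 | 2-[(1R,3R)-1-methyl-2-methylidene-3-(propan-2-yl)cyclopentyl]acetic acid | OC(=O)C[C@@]1(C)CC[C@H](C(C)C)C1=C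
F8 | step 7 | spiro-ozonide of F7 (1,2,4-trioxolane spiro-fused at C7; mixture at the spiro carbon) | OC(=O)C[C@@]1(C)CC[C@H](C(C)C)C12OCOO2
F9 | step 7 | 2-[(1R,3R)-1-methyl-2-oxo-3-(propan-2-yl)cyclopentyl]acetic acid | OC(=O)C[C@@]1(C)CC[C@H](C(C)C)C1=O
F10 | step 7 | 2-[(1R,2S,3R)-2-hydroxy-1-methyl-2-(3-methylbut-3-en-1-yl)-3-(propan-2-yl)cyclopentyl]acetic acid | OC(=O)C[C@@]1(C)CC[C@H](C(C)C)[C@@]1(O)CCC(C)=C
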